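A molar of target costs two molar of reagent, so I count this flask in molar.

    reagent + intermediate B ⇌ intermediate C (K1 = 1.4 M⁻¹, k1 = 3.5 × 10⁻⁴ M⁻¹ s⁻¹)
    crystals ⇌ target, rate k2*(cs2 - [target]) while solid is left; crystals form when [target] > cs2 (cs2 = 0.86 M, k2 = 0.032 s⁻¹)
    substrate ⇌ intermediate A (K3 = 1.7, k3 = 8.0 × 10⁻⁴ s⁻¹)
    reagent + intermediate A → intermediate B (k4 = 1.7 × 10⁻⁴ M⁻¹ s⁻¹)
    intermediate C ⇌ target (K5 = 1.0, k5 = 6.5 × 10⁻⁴ s⁻¹)

substrate 1.5 M; reagent 2.25 M; time 5.0 h

1. target and crystals together at 5.0 h, in percent of the substrate charged
2. concentration of target in solution at 80 min, in percent of saturation
3. the change that raises the amount of target and crystals together at 5.0 h, in percent of the substrate charged most ("none" if none brings more than 2 percentage points) (red / ochre / grey / none)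
4. amount of target and crystals together at 5.0 h, in percent of the substrate charged, after ochre

- red: doubling the dissolution coefficient of step 2, all else as stated
- ochre: doubling the solubility in step 2, all else as stated
- grey: doubling the amount of reagent, all else as stated

- for target the crystals are counted in
- as a solid, counted per litre of solution: crystals
- run time (flask): 5.0 h

**Main chain.** I start with the forward path: substrate to intermediate A, then intermediate B, intermediate C and target. I turn the constants into forward half-lives at the charged amounts. Steps 3, 1 and 5 give 0.24 h, 0.24 h and 0.30 h. Step 4, for intermediate A at charged reagent, gives 0.503 h. Each is shorter than the run of 5.0 h. So I reckon from the charge. Reagent is the limiting reagent, and the cap is 75.0% of the substrate charged.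

**Step five back.** Now I let target fall back to intermediate C. This pair relaxes with a half-life of 0.148 h, shorter than the run. The target share is 50.0%, the part of target and intermediate C together that stands as target once step 5 has relaxed. The cap therefore drops to 37.5%.

**The rest.** Step 1 also runs back, so I expect some material to wait as intermediate B. At the start its constant times reagent is 3.1, but that product falls as reagent is used. I expect less than my bound, and I stop there. The bound means 0.562 M of dissolved target, less than the solubility of 0.86 M. So I commit to no crystals, no gain from red or ochre, and grey as the choice.

**The forecast.** It gives 21% for y, 24% for sat, grey as best and 21% for yb. Its grounds: “No crystals ever form, so red and ochre change nothing”. Its y lies below my bound.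

**The simulation.** It gives 21.4% for y and 18.9% for sat. The best change is grey, worth 19 percentage points, while red brings 0 points and ochre 0 points. After ochre, yb is 21.4%, so the solubility makes no difference here.

**Even split.** At 5.00 h this flask holds 21.4% as target and 21.4% as intermediate C, a read share of 50.0% against the target share of 50.0%. The flask with 0.60 M of substrate holds 35.0% and 35.7%, a read share of 49.5%. In the flask as charged, the falling back of target to intermediate C is the largest single effect on y. The run of that flask without it gives 57.3% instead of 21.4%, which covers 46% of what is missing.

(The numbers of this flask were drawn at random within sensible limits; the result is computed.)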